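## The problem

The target 13 is an open-chain α-hydroxydihydrochalcone. Ring A (2-hydroxy-4-geranyloxyphenyl) and ring B (4-hydroxyphenyl) are joined only by the chain C(=O)–CH(OH)–CH2, so no ring has to be closed. The question is which of the four chain bonds (ring A–CO, CO–CHOH, CHOH–CH2, CH2–ring B) to form, and in what order. The single stereocentre, the R carbinol carbon, has no neighbour that could direct its formation, so it must be bought or set by a reagent, and it controls nothing else. It is also the most fragile atom: as the α-carbon of an aryl ketol it racemises by enolisation and can transpose through the ene-diol, which rules out strong base or acid late in the route. The geranyl aryl ether is the second fragile group. It ionises with Brønsted or Lewis acids, is cleaved by zerovalent palladium, and its two trisubstituted alkenes exclude hydrogenolysis, electrophilic halogenation and peracids once it is in place. Ring A also demands that the two resorcinol oxygens be told apart: free ortho to the ketone, geranylated para to it. The enabling feature is that C(=O), CH(OH) and CH2 of the chain are C1, C2 and C3 of malic acid, with C1 of ring B standing where the C4 carboxyl carbon was. (R)-Malic acid 1 therefore supplies the stereocentre, its acetonide distinguishes the two carboxyl groups, and the free C4 carboxyl can be exchanged for the aryl ring by decarboxylative coupling.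

## Retrosynthesis

**13 ⇒ 12 (O–Si bond of ring B).** A silyl ether is the only phenol protection that can be removed last without acid, hydrogen or zerovalent palladium, none of which the geranyl ether of 13 tolerates. Precursor 12 differs from 13 only in this group. The forward step must liberate the phenol without enolising the ketol, which calls for buffered fluoride.

**12 ⇒ 9 + 6, through 10 and 11 (ring A C1–carbonyl bond).**
- Against the neighbouring cuts: cutting CO–CHOH would require the stereocentre to be created during bond formation, and cutting CHOH–CH2 would require alkylation of an α-oxy ketone enolate. The ring A–CO cut leaves the stereocentre untouched inside the acyl donor.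
- Polarity: making ring A the electron-rich arene in an acylation would need a Lewis acid in the presence of the geranyl ether. Ring A is therefore the nucleophile, the aryllithium phenoxide 10 made from bromophenol 9.
- Acyl donor: dioxolanone 6 is an activated lactone whose acetonide is both the hydroxyl protection and the leaving group. Protonation of the tetrahedral adduct 11 releases the ketone and the free hydroxyl together.
- Unprotected ortho oxygen: carrying it as a lithium phenoxide avoids a protecting group that would later have to be removed beside the geranyl ether. If 11 collapses early, the ortho-phenoxide also makes the ketone too electron-rich for a second addition.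
- Demand on the forward reaction: carbonyl addition must outrun deprotonation at C5 of 6.

**6 ⇒ 3 + 5 (benzylic CH2–ring B bond, the key cut).** This cut converts the chain into malic acid. The ring carbonyl, C5 and the exocyclic CH2 of 6 are C1, C2 and C3 of the acid, and the ring B carbon replaces the C4 carboxyl. The neighbouring cut, C5–CH2, would mean alkylating a glycolate enolate and creating the stereocentre with an auxiliary. Both precursors are simple: redox-active ester 3 and aryl iodide 5. The forward reaction must join a primary sp3 carbon bearing a β-oxygen to an sp2 carbon, leave the C5–H bond alone, and tolerate an activated lactone and a silyl ether. A nickel-electrocatalytic decarboxylative arylation meets these demands.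

**3 ⇒ 2 ⇒ 1 and 5 ⇒ 4 (ester C–O, two acetal C–O bonds, O–Si).** The α-hydroxy acid of 1 closes the five-membered acetonide and leaves the C4 carboxyl of 2 free for activation as the N-acyloxyphthalimide 3. The descriptor R of 1 carries through to 13 because the priority order OH > carbonyl carbon > CH2 is the same throughout. Silyl ether 5 comes from 4-iodophenol 4 in one step.

**9 ⇒ 7 + 8 (O–CH2 bond of the geranyl ether).** Installing the geranyl group on 4-bromoresorcinol 7 with geranyl bromide 8 before the organometallic step means no electrophilic or acidic chemistry follows it. The forward reaction must mono-alkylate the hydroxyl remote from bromine.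

## Roads not taken

**Alternative 1: ring A built by Diels–Alder benzannulation.**
- Cut: two bonds of ring A, C1–C2 and C5–C6 (C1 bearing the acyl chain, C2 the hydroxyl).
- Forward: the vinylketene acetal A1 (geranyloxy at C3) and the chiral ynone A2 undergo [4+2] cycloaddition. The adduct aromatises by loss of methanol and the silyl group to give the bis-silyl ether A3.
- Merit: the polarity of A1 fixes the hydroxyl ortho and the geranyloxy para to the ketone. No regioselective alkylation of a resorcinol and no aryl-metal reagent are needed. In this respect it is better than the chosen plan, which depends on the selective alkylation of 7 in step 5.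
- Weak points: the geranyl–O–C(=CH2) unit of A1 is an allyl vinyl ether set up for a [3,3] shift of the geranyl group to carbon under thermal conditions. Making A1 requires O-geranylation of a β-keto ester enolate, which normally alkylates on carbon. A2 places the stereocentre α to an ynone, where it is more acidic than in any intermediate of the chosen route. A2 must still be made from the same protected (R)-α-hydroxy acid that the chosen route reaches as 6, so the benzannulation adds a diene and an ynone synthesis without removing the chiral-pool work.
- Comparison: the chosen plan buys ring A as an arene and attaches it in one step. Against the regiochemical certainty of A3 it sets a shorter sequence and a fallback for step 5.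

**Alternative 2: enantioselective cross silyl benzoin.**
- Cut: the CO–CHOH bond.
- Forward: a lithium TADDOL-phosphite adds to the ring A acylsilane A4. A [1,2]-Brook shift gives an acyl-anion equivalent that adds to the arylacetaldehyde A5. A 1,4-silyl transfer and loss of the phosphite then give the tris-silyl ether A6, with the R carbinol set by the catalyst.
- Merits: it is the most convergent plan. The stereocentre is made catalytically, either enantiomer is accessible, no electrolysis is needed, and the mechanism fixes which partner becomes the ketone. In convergence and in independence from the less common enantiomer of malic acid it is better than the chosen plan.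
- Weak points: A5 has acidic benzylic α-protons, so it is prone to enolisation and self-condensation under the basic metallophosphite. The reaction type is best established for non-enolisable aldehydes. A4 carries an ortho silyloxy group and a para alkoxy group, so it is both hindered and electron-rich toward phosphite addition. Its preparation needs an umpolung sequence on the corresponding benzaldehyde, whose unmasking must spare the geranyl alkenes. Any shortfall in enantioselectivity would go straight into the target.
- Comparison: the chosen plan sets against this a stereocentre of full enantiomeric purity from the first step, and two couplings whose substrate classes match their precedent.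

**Alternative 3: C-acylation of a vinylogous ester, then aromatisation.**
- Cut: the ring A C1–carbonyl bond, as in the chosen endgame, but with ring A at the cyclohexenone oxidation level.
- Forward: the kinetic C6 enolate of A7 (two equivalents of LDA, because the product is more acidic) attacks the acyl imidazole A8 to give the chelated enol A9. Dehydrogenation then has to deliver ring A.
- Merit: the ring A pattern is unambiguous, since the acyl group enters next to the carbonyl that becomes the free hydroxyl and the geranyl group is already on the correct oxygen. No halogen–metal exchange is needed. Here it matches alternative 1 and is better than step 5 of the chosen plan.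
- Weak points: the aromatisation of A9 must remove two hydrogens in the presence of two trisubstituted alkenes, an allylic ether and an α-silyloxy ketone flanked by a 1,3-dicarbonyl system. Quinone oxidants, halogenation–elimination, selenoxide elimination and palladium dehydrogenation each threaten one of these. A7 must be made by acid-catalysed etherification with an ionisable allylic alcohol, or by O-alkylation of a 1,3-diketone enolate that prefers carbon. A8 meets excess amide base and may epimerise. The chiral acid must still be made as in the chosen route.
- Comparison: the route is longer and ends with its riskiest operation. The chosen plan uses an aromatic ring A throughout and finishes with a buffered desilylation.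

Key step: step 4

## Route

Step 1
Reactants: 1 (R)-malic acid
Product: 2 2-[(4R)-2,2-dimethyl-5-oxo-1,3-dioxolan-4-yl]acetic acid
Conditions: 2,2-dimethoxypropane, p-TsOH·H2O (cat.), rt
Reagents that add atoms: 2,2-dimethoxypropane, COC(C)(C)OC
Why: Acid-catalysed acetal exchange; the α-hydroxy acid closes the five-membered dioxolanone in preference to a six-membered ring through the remote carboxyl, so the C4 carboxyl stays free. The stereocentre is not touched.

Step 2
Reactants: 2 2-[(4R)-2,2-dimethyl-5-oxo-1,3-dioxolan-4-yl]acetic acid
Product: 3 1,3-dioxoisoindolin-2-yl 2-[(4R)-2,2-dimethyl-5-oxo-1,3-dioxolan-4-yl]acetate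
Conditions: N-hydroxyphthalimide, DIC, DMAP (cat.), CH2Cl2, 0 °C to rt
Reagents that add atoms: N-hydroxyphthalimide, ON1C(=O)c2ccccc2C1=O
Why: Carbodiimide esterification of a primary carboxylic acid to its redox-active N-acyloxyphthalimide. The weakly nucleophilic N-hydroxyimide and catalytic DMAP should leave the dioxolanone intact.

Step 3
Reactants: 4 4-iodophenol
Product: 5 tert-butyl(4-iodophenoxy)dimethylsilane
Conditions: TBSCl, imidazole, CH2Cl2, rt
Reagents that add atoms: tert-butyldimethylsilyl chloride, CC(C)(C)[Si](C)(C)Cl
Why: Standard silylation of a phenol. The silyl ether removes the acidic proton for steps 4 and 6 and is later cleaved by fluoride without acid, hydrogen or palladium.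

Step 4
Reactants: 3 1,3-dioxoisoindolin-2-yl 2-[(4R)-2,2-dimethyl-5-oxo-1,3-dioxolan-4-yl]acetate (1.5 equiv); 5 tert-butyl(4-iodophenoxy)dimethylsilane (1.0 equiv)
Product: 6 (5R)-5-{4-[(tert-butyldimethylsilyl)oxy]benzyl}-2,2-dimethyl-1,3-dioxolan-4-one
Conditions: NiCl2·6H2O (20 mol %), 2,2′-bipyridine (20 mol %), AgNO3 (0.3 equiv), NMP, Mg anode, reticulated vitreous carbon cathode, constant current, rt, undivided cell
Reagents that add atoms: none
Why: Cathodic reduction converts the bipyridine-ligated divalent nickel salt into low-valent nickel, which inserts into the C–I bond of 5 to give an arylnickel species. Single-electron reduction of the phthalimide ester 3, at the silver-coated cathode or by low-valent nickel, fragments it into phthalimide anion, CO2 and the primary radical at the exocyclic CH2 of the dioxolanone. The arylnickel captures this radical and the resulting trivalent alkyl(aryl)nickel undergoes reductive elimination, forming the CH2–ring B bond, while the magnesium anode supplies the electrons and Mg2+ as counter-ion. The closest known reaction type is the nickel-electrocatalytic decarboxylative arylation of redox-active esters with aryl halides, which has been applied to esters derived from chiral-pool amino and hydroxy acids. No ring closes and no stereocentre is created; the R centre at C5 is retained because the radical sits one carbon away and the C5–H bond is never broken. Cross-coupling must outrun aryl homocoupling, radical dimerisation, hydrogen-atom capture and β-hydride loss from the alkylnickel: the iodide ensures fast oxidative addition so an arylnickel trap is always present, the bipyridine ligand favours radical capture and rapid reductive elimination, and the silver deposit lowers the working potential so that 3 is not reduced faster than it is used. The silyl ether and the lactone acetal carry no acidic proton and are not reduced at this potential.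

Step 5
Reactants: 7 4-bromoresorcinol (1.2 equiv); 8 geranyl bromide (1.0 equiv)
Product: 9 2-bromo-5-{[(2E)-3,7-dimethylocta-2,6-dien-1-yl]oxy}phenol
Conditions: K2CO3 (1.0 equiv), acetone, rt
Reagents that add atoms: none
Why: Williamson ether synthesis by SN2 at the primary allylic bromide, which keeps the E alkene. The hydroxyl para to bromine is less hindered and its phenoxide more nucleophilic than the one flanked by bromine, so mono-alkylation should occur mainly there; limiting 8 and one equivalent of base suppress dialkylation.

Step 6
Reactants: 9 2-bromo-5-{[(2E)-3,7-dimethylocta-2,6-dien-1-yl]oxy}phenol (1.5 equiv); 6 (5R)-5-{4-[(tert-butyldimethylsilyl)oxy]benzyl}-2,2-dimethyl-1,3-dioxolan-4-one (1.0 equiv)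
Product: 12 (2R)-3-{4-[(tert-butyldimethylsilyl)oxy]phenyl}-1-(4-{[(2E)-3,7-dimethylocta-2,6-dien-1-yl]oxy}-2-hydroxyphenyl)-2-hydroxypropan-1-one, via lithium 5-(geranyloxy)-2-lithiophenoxide 10 (not isolated), via dilithium hemiketal adduct 11 (not isolated)
Conditions: 9, n-BuLi (1.0 equiv per 9) then t-BuLi (2.0 equiv per 9), THF, −78 °C; add 6, −78 to −40 °C; sat. aq. NH4Cl
Reagents that add atoms: none
Why: Deprotonation and bromine–lithium exchange give the aryllithium phenoxide 10, and the t-BuLi is fully consumed before 6 is added. Acyl substitution on the activated lactone gives hemiketal 11 (epimers at the new carbon, which becomes the ketone), which on protonation opens with loss of acetone to the α-hydroxy ketone, a known way from 1,3-dioxolan-4-ones to ketols. The low temperature favours addition over deprotonation at C5, so the R centre should be retained, and the ortho-phenoxide deactivates the ketone toward a second addition.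

Step 7
Reactants: 12 (2R)-3-{4-[(tert-butyldimethylsilyl)oxy]phenyl}-1-(4-{[(2E)-3,7-dimethylocta-2,6-dien-1-yl]oxy}-2-hydroxyphenyl)-2-hydroxypropan-1-one
Product: 13 (2R)-1-(4-{[(2E)-3,7-dimethylocta-2,6-dien-1-yl]oxy}-2-hydroxyphenyl)-2-hydroxy-3-(4-hydroxyphenyl)propan-1-one (CNP0159413.1)
Conditions: TBAF, AcOH, THF, 0 °C
Reagents that add atoms: none
Why: Fluoride cleavage of an aryl silyl ether. The acetic acid buffer keeps the medium from enolising the ketol, and the geranyl ether and alkenes are inert to fluoride.

## Compound list

1 | (R)-malic acid, (2R)-2-hydroxybutanedioic acid | OC(=O)C[C@@H](O)C(=O)O | starting material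
2 | 2-[(4R)-2,2-dimethyl-5-oxo-1,3-dioxolan-4-yl]acetic acid | CC1(C)OC(=O)[C@@H](CC(=O)O)O1 | intermediate
3 | 1,3-dioxoisoindolin-2-yl 2-[(4R)-2,2-dimethyl-5-oxo-1,3-dioxolan-4-yl]acetate | CC1(C)OC(=O)[C@@H](CC(=O)ON2C(=O)c3ccccc3C2=O)O1 | intermediate
4 | 4-iodophenol | Oc1ccc(I)cc1 | starting material
5 | tert-butyl(4-iodophenoxy)dimethylsilane | Ic1ccc(O[Si](C)(C)C(C)(C)C)cc1 | intermediate
6 | (5R)-5-{4-[(tert-butyldimethylsilyl)oxy]benzyl}-2,2-dimethyl-1,3-dioxolan-4-one | CC1(C)OC(=O)[C@@H](Cc2ccc(O[Si](C)(C)C(C)(C)C)cc2)O1 | intermediate
7 | 4-bromoresorcinol, 4-bromobenzene-1,3-diol | Oc1ccc(Br)c(O)c1 | starting material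
8 | geranyl bromide, (2E)-1-bromo-3,7-dimethylocta-2,6-diene | CC(C)=CCC/C(C)=C/CBr | starting material
9 | 2-bromo-5-{[(2E)-3,7-dimethylocta-2,6-dien-1-yl]oxy}phenol | CC(C)=CCC/C(C)=C/COc1ccc(Br)c(O)c1 | intermediate
10 | lithium 5-{[(2E)-3,7-dimethylocta-2,6-dien-1-yl]oxy}-2-lithiophenoxide | CC(C)=CCC/C(C)=C/COc1ccc([Li])c(O[Li])c1 | intermediate (not isolated)
11 | dilithium salt of (5R)-5-{4-[(tert-butyldimethylsilyl)oxy]benzyl}-4-(4-{[(2E)-3,7-dimethylocta-2,6-dien-1-yl]oxy}-2-hydroxyphenyl)-2,2-dimethyl-1,3-dioxolan-4-ol, epimers at C4 | CC(C)=CCC/C(C)=C/COc1ccc(c(O[Li])c1)C1(O[Li])OC(C)(C)O[C@@H]1Cc1ccc(O[Si](C)(C)C(C)(C)C)cc1 | intermediate (not isolated)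
12 | (2R)-3-{4-[(tert-butyldimethylsilyl)oxy]phenyl}-1-(4-{[(2E)-3,7-dimethylocta-2,6-dien-1-yl]oxy}-2-hydroxyphenyl)-2-hydroxypropan-1-one | CC(C)=CCC/C(C)=C/COc1ccc(C(=O)[C@H](O)Cc2ccc(O[Si](C)(C)C(C)(C)C)cc2)c(O)c1 | intermediate
13 | (2R)-1-(4-{[(2E)-3,7-dimethylocta-2,6-dien-1-yl]oxy}-2-hydroxyphenyl)-2-hydroxy-3-(4-hydroxyphenyl)propan-1-one | CC(C)=CCC/C(C)=C/COc1ccc(C(=O)[C@H](O)Cc2ccc(O)cc2)c(O)c1 | target

## Step count and least certain steps

Total: 7 steps. Longest linear sequence: 5 steps (steps 1, 2, 4, 6, 7). Steps 3 and 5 are one-step branches for ring B and ring A.

**Step 4 (key step).** The likeliest failure is unproductive consumption of the redox-active ester. If the primary radical forms faster than the arylnickel can capture it, it ends in hydrogen-atom abstraction from solvent, dimerisation, or β-hydride loss from the alkylnickel. The electron-rich aryl iodide is then diverted to homocoupling or protodehalogenation. Passivation of the magnesium anode by its salts may also stall the current. The fallback sets out from 5 and 3 and comes back at 6. Zinc insertion into 5 (Zn dust, LiCl, THF, 50 °C) gives {4-[(tert-butyldimethylsilyl)oxy]phenyl}zinc iodide F1. F1 is coupled with 3 under NiCl2·DME and 4,4′-di-tert-butyl-2,2′-bipyridine in THF/DMF at rt, a decarboxylative Negishi arylation of the redox-active ester. This is a redox-neutral coupling with a preformed aryl nucleophile, so it needs no electrolysis and no balance between two reduction events.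

**Step 6.** The likeliest failure is proton abstraction at C5 of 6 by the strongly basic aryllithium phenoxide in competition with carbonyl addition. This would erode the stereocentre through the planar dioxolanone enolate. Incomplete bromine–lithium exchange on the electron-rich phenoxide, and early collapse of the adduct followed by a second addition, are lesser concerns. The fallback sets out from 6 and comes back at 12. The dioxolanone is opened with N,O-dimethylhydroxylamine hydrochloride and i-PrMgCl (THF, −20 °C), with loss of acetone, to give (2R)-3-{4-[(tert-butyldimethylsilyl)oxy]phenyl}-2-hydroxy-N-methoxy-N-methylpropanamide F2. Its hydroxyl is deprotonated with one equivalent of i-PrMgCl and the resulting alkoxide is treated with 10 at −78 to 0 °C. The neighbouring alkoxide disfavours α-deprotonation of the amide and the chelated tetrahedral intermediate prevents over-addition, so aqueous work-up should give 12.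

**Step 5.** The likeliest failure is alkylation at the wrong oxygen or at both. The hydroxyl ortho to bromine is the more acidic and holds most of the phenoxide charge at equilibrium, and the resorcinol ring can also be geranylated on carbon. The fallback sets out from 7 and comes back at 13. It takes regiocontrol from the ketone instead of the bromide.
- 7 is bis-protected with chloromethyl methyl ether and i-Pr2NEt to give 1-bromo-2,4-bis(methoxymethoxy)benzene F3.
- Exchange with n-BuLi (THF, −78 °C) gives [2,4-bis(methoxymethoxy)phenyl]lithium F4.
- Addition of F4 to 6 and work-up as in step 6 gives (2R)-1-[2,4-bis(methoxymethoxy)phenyl]-3-{4-[(tert-butyldimethylsilyl)oxy]phenyl}-2-hydroxypropan-1-one F5.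
- HCl in methanol, then TBAF/AcOH, removes all three protecting groups before any geranyl group is present, giving (2R)-1-(2,4-dihydroxyphenyl)-2-hydroxy-3-(4-hydroxyphenyl)propan-1-one F6.
- F6 is alkylated with 8 and one equivalent of K2CO3 in acetone. The ring A hydroxyl para to the ketone is the most acidic phenol, the ortho hydroxyl is tied up in a hydrogen bond to the carbonyl, and the ring B phenol is markedly less acidic, so mono-geranylation should give 13.

## Further compounds

F1 | step 4 | {4-[(tert-butyldimethylsilyl)oxy]phenyl}zinc iodide | CC(C)(C)[Si](C)(C)Oc1ccc([Zn]I)cc1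
F2 | step 6 | (2R)-3-{4-[(tert-butyldimethylsilyl)oxy]phenyl}-2-hydroxy-N-methoxy-N-methylpropanamide | CON(C)C(=O)[C@H](O)Cc1ccc(O[Si](C)(C)C(C)(C)C)cc1
F3 | step 5 | 1-bromo-2,4-bis(methoxymethoxy)benzene | COCOc1ccc(Br)c(OCOC)c1
F4 | step 5 | [2,4-bis(methoxymethoxy)phenyl]lithium | COCOc1ccc([Li])c(OCOC)c1
F5 | step 5 | (2R)-1-[2,4-bis(methoxymethoxy)phenyl]-3-{4-[(tert-butyldimethylsilyl)oxy]phenyl}-2-hydroxypropan-1-one | COCOc1ccc(C(=O)[C@H](O)Cc2ccc(O[Si](C)(C)C(C)(C)C)cc2)c(OCOC)c1
F6 | step 5 | (2R)-1-(2,4-dihydroxyphenyl)-2-hydroxy-3-(4-hydroxyphenyl)propan-1-one | Oc1ccc(C(=O)[C@H](O)Cc2ccc(O)cc2)c(O)c1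
A1 | alternative 1 | {[3-{[(2E)-3,7-dimethylocta-2,6-dien-1-yl]oxy}-1-methoxybuta-1,3-dien-1-yl]oxy}trimethylsilane | CC(C)=CCC/C(C)=C/COC(=C)C=C(OC)O[Si](C)(C)C
A2 | alternative 1 | (4R)-4-[(tert-butyldimethylsilyl)oxy]-5-{4-[(tert-butyldimethylsilyl)oxy]phenyl}pent-1-yn-3-one | C#CC(=O)[C@H](O[Si](C)(C)C(C)(C)C)Cc1ccc(O[Si](C)(C)C(C)(C)C)cc1
A3 | alternative 1 | (2R)-2-[(tert-butyldimethylsilyl)oxy]-3-{4-[(tert-butyldimethylsilyl)oxy]phenyl}-1-(4-{[(2E)-3,7-dimethylocta-2,6-dien-1-yl]oxy}-2-hydroxyphenyl)propan-1-one | CC(C)=CCC/C(C)=C/COc1ccc(C(=O)[C@H](O[Si](C)(C)C(C)(C)C)Cc2ccc(O[Si](C)(C)C(C)(C)C)cc2)c(O)c1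
A4 | alternative 2 | (2-[(tert-butyldimethylsilyl)oxy]-4-{[(2E)-3,7-dimethylocta-2,6-dien-1-yl]oxy}phenyl)(triethylsilyl)methanone | CC(C)=CCC/C(C)=C/COc1ccc(C(=O)[Si](CC)(CC)CC)c(O[Si](C)(C)C(C)(C)C)c1
A5 | alternative 2 | 2-{4-[(tert-butyldimethylsilyl)oxy]phenyl}acetaldehyde | O=CCc1ccc(O[Si](C)(C)C(C)(C)C)cc1
A6 | alternative 2 | (2R)-1-(2-[(tert-butyldimethylsilyl)oxy]-4-{[(2E)-3,7-dimethylocta-2,6-dien-1-yl]oxy}phenyl)-3-{4-[(tert-butyldimethylsilyl)oxy]phenyl}-2-[(triethylsilyl)oxy]propan-1-one | CC(C)=CCC/C(C)=C/COc1ccc(C(=O)[C@H](O[Si](CC)(CC)CC)Cc2ccc(O[Si](C)(C)C(C)(C)C)cc2)c(O[Si](C)(C)C(C)(C)C)c1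
A7 | alternative 3 | 3-{[(2E)-3,7-dimethylocta-2,6-dien-1-yl]oxy}cyclohex-2-en-1-one | CC(C)=CCC/C(C)=C/COC1=CC(=O)CCC1
A8 | alternative 3 | (2R)-2-[(tert-butyldimethylsilyl)oxy]-3-{4-[(tert-butyldimethylsilyl)oxy]phenyl}-1-(1H-imidazol-1-yl)propan-1-one | O=C([C@H](O[Si](C)(C)C(C)(C)C)Cc1ccc(O[Si](C)(C)C(C)(C)C)cc1)n1ccnc1
A9 | alternative 3 | (2R)-2-[(tert-butyldimethylsilyl)oxy]-3-{4-[(tert-butyldimethylsilyl)oxy]phenyl}-1-(4-{[(2E)-3,7-dimethylocta-2,6-dien-1-yl]oxy}-2-hydroxycyclohexa-1,3-dien-1-yl)propan-1-one | CC(C)=CCC/C(C)=C/COC1=CC(O)=C(CC1)C(=O)[C@H](O[Si](C)(C)C(C)(C)C)Cc1ccc(O[Si](C)(C)C(C)(C)C)cc1
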